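**Retrosynthetic overview**

1. 16 ⇒ 14 ⇒ 13 ⇒ 11: the benzoates are removed in reverse order of introduction (O5 last, placed by tin-acetal control after the acetonide is opened; O7 and O2 together), leading back to triol acetonide 11.
2. 11 ⇒ 9: C1–O and C7–O are disconnected together as a hydroxyl-directed syn-dihydroxylation of the exocyclic C1=C7 alkene, which sets the quaternary centre C1.
3. 9 ⇒ 7 ⇒ 5 ⇒ 4: C7 comes from titanium methylenation of the C1 ketone (O2 silylated meanwhile); diol 5 arises by loss of either of the two homotopic acetonides of 4.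
4. 4 ⇒ 3 ⇒ 1: C3=C4 comes from the trans O3/O4 diol of L-chiro-inositol diacetonide. The six-membered carbocycle is the cyclitol ring throughout, so no carbocycle is formed; only the two dioxolane protecting rings are made (step 1), and the last one is opened in step 10.
5. Feature: in the cyclohex-3-ene ring (C1 = quaternary carbinol carrying C7H2OBz, C2–OBz, C3=C4, C5–OBz, C6–OH) the oxygens on C2, C1, C6 and C5 are cis, trans, cis. With C7 set aside this is the twofold-symmetric conduritol E pattern, which L-chiro-inositol contains as O2, O1, O6, O5, so its two ends are homotopic.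

Key step: step 8

Remark on the chemistry: ring atoms carry the target numbering throughout (C1 quaternary, C2, C3=C4, C5, C6, exocyclic C7). C1–C6 of L-chiro-inositol, in the order of its SMILES, become C1–C6 of the target; the twofold axis makes the reverse assignment the same compound.

**Route**

Step 1
Reactants: 1 L-chiro-inositol; 2 2,2-dimethoxypropane
Product: 3 1,2:5,6-di-O-isopropylidene-L-chiro-inositol
Conditions: 2 (2.5 equiv), p-TsOH·H2O (cat.), DMF, rt; Et3N quench
Reagents that add atoms: 2,2-dimethoxypropane (2), COC(C)(C)OC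
Why: Acid-catalysed transketalisation (acetonide formation) under thermodynamic control should ketalise only the two cis-vicinal pairs O1/O2 and O5/O6 as cis-fused dioxolanes and leave the trans O3/O4 diol free, because a trans-fused dioxolane on the ring is strained and labile; no stereocentre is affected.

Step 2
Reactants: 3 1,2:5,6-di-O-isopropylidene-L-chiro-inositol
Product: 4 3,4-didehydro-3,4-dideoxy-1,2:5,6-di-O-isopropylidene-L-chiro-inositol (conduritol E diacetonide; C3=C4; all four oxygen-bearing carbons S; twofold-symmetric)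
Conditions: PPh3 (4 equiv), imidazole (4 equiv), I2 (3 equiv), toluene, reflux
Reagents that add atoms: none
Why: Garegg–Samuelsson olefination: the vicinal trans-diol is activated as alkoxyphosphonium/iodide and undergoes iodide-induced reductive elimination to the C3=C4 alkene, with imidazole buffering HI so the ketals survive; the two carbinol centres are erased and the other four are untouched.

Step 3
Reactants: 4 conduritol E diacetonide
Product: 5 (3aS,6S,7S,7aR)-2,2-dimethyl-3a,6,7,7a-tetrahydro-1,3-benzodioxole-6,7-diol (C1–OH and C2–OH free and cis, on the face opposite the C5/C6 acetonide)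
Conditions: AcOH–H2O (4:1), 40 °C, stopped at partial conversion; recovered 4 recycled
Reagents that add atoms: none
Why: Controlled acid hydrolysis of one isopropylidene ketal; because the twofold axis of 4 interchanges the two acetonides, loss of either gives the same diol, and the only selectivity needed (mono versus double cleavage) is handled by stopping early and recycling.

Step 4
Reactants: 5 (3aS,6S,7S,7aR)-2,2-dimethyl-3a,6,7,7a-tetrahydro-1,3-benzodioxole-6,7-diol
Product: 6 (3aS,6S,7R,7aR)-6-{[tert-butyl(dimethyl)silyl]oxy}-2,2-dimethyl-3a,6,7,7a-tetrahydro-1,3-benzodioxol-7-ol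
Conditions: TBSCl (1.05 equiv), imidazole, DMF, −20 → 0 °C
Reagents that add atoms: tert-butyldimethylsilyl chloride, CC(C)(C)[Si](C)(C)Cl
Why: Kinetic monosilylation (silyl ether formation) should occur at the allylic C2 hydroxyl, which is flanked by a planar alkene carbon, in preference to the C1 hydroxyl, which lies between two oxygenated sp3 carbons.

Step 5
Reactants: 6 (3aS,6S,7R,7aR)-6-{[tert-butyl(dimethyl)silyl]oxy}-2,2-dimethyl-3a,6,7,7a-tetrahydro-1,3-benzodioxol-7-ol
Product: 7 (3aS,6S,7aS)-6-{[tert-butyl(dimethyl)silyl]oxy}-2,2-dimethyl-3a,7a-dihydro-1,3-benzodioxol-7(6H)-one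
Conditions: Dess–Martin periodinane, NaHCO3, CH2Cl2, 0 °C → rt
Reagents that add atoms: none
Why: Dess–Martin oxidation of the secondary C1 alcohol under buffered, non-basic conditions, chosen so that the α-stereocentres C2 and C6 are not epimerised and no β-oxygen is eliminated.

Step 6
Reactants: 7 (3aS,6S,7aS)-6-{[tert-butyl(dimethyl)silyl]oxy}-2,2-dimethyl-3a,7a-dihydro-1,3-benzodioxol-7(6H)-one
Product: 8 tert-butyl(dimethyl){[(3aS,6S,7aR)-2,2-dimethyl-7-methylidene-3a,6,7,7a-tetrahydro-1,3-benzodioxol-6-yl]oxy}silane
Conditions: Cp2TiMe2 (3 equiv), toluene, 65 °C, dark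
Reagents that add atoms: dimethyltitanocene Cp2TiMe2, C[Ti+2]C.c1cc[cH-]c1.c1cc[cH-]c1
Why: Petasis methylenation: thermally generated Cp2Ti=CH2 adds to the ketone by [2+2] cycloaddition and the oxatitanacyclobutane collapses to the C1=C7 alkene; the reagent is non-basic, so the enolisable, elimination-prone ketone is not deprotonated, and no stereocentre is formed.

Step 7
Reactants: 8 tert-butyl(dimethyl){[(3aS,6S,7aR)-2,2-dimethyl-7-methylidene-3a,6,7,7a-tetrahydro-1,3-benzodioxol-6-yl]oxy}silane
Product: 9 (3aS,6S,7aR)-2,2-dimethyl-7-methylidene-3a,6,7,7a-tetrahydro-1,3-benzodioxol-6-ol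
Conditions: TBAF, THF, 0 °C
Reagents that add atoms: none
Why: Fluoride-mediated desilylation frees the C2 hydroxyl that directs the next step; the acetonide and both alkenes are inert to TBAF.

Step 8
Reactants: 9 (3aS,6S,7aR)-2,2-dimethyl-7-methylidene-3a,6,7,7a-tetrahydro-1,3-benzodioxol-6-ol
Product: 11 (3aS,6S,7S,7aS)-7-(hydroxymethyl)-2,2-dimethyl-3a,6,7,7a-tetrahydro-1,3-benzodioxole-6,7-diol, via cyclic osmate ester TMEDA chelate 10 (not isolated)
Conditions: OsO4 (1.05 equiv), TMEDA (1.1 equiv), CH2Cl2, −78 °C; then aq Na2SO3, THF, reflux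
Reagents that add atoms: osmium tetroxide, O=[Os](=O)(=O)=O; TMEDA (N,N,N',N'-tetramethylethane-1,2-diamine), CN(C)CCN(C)C, which stays in 10 only
Why: The diamine makes the oxo ligands of OsO4 good hydrogen-bond acceptors, so the complex is held by the free C2 hydroxyl of 9 and adds by [3+2] cycloaddition to the C1=C7 methylidene, giving the chelated osmate ester 10 of hexavalent osmium, whose hydrolytic cleavage releases the C1 and C7 hydroxyls. The closest known reaction type is the hydrogen-bond-directed syn-dihydroxylation of cyclic allylic alcohols with OsO4/TMEDA. No ring of the product is closed (the osmate ring is transient); only the C1–O and C7–O bonds are made. The one new stereocentre, C1, is set by oxygen delivery to the alkene face syn to the C2 hydroxyl, which is also the face opposite the cis-fused C5/C6 acetonide, so directing and steric effects agree and place O1 cis to O2 and trans to O6. The step needs chemoselectivity for the exocyclic alkene over the ring alkene C3=C4, which is also allylic to the C2 hydroxyl. The unhindered CH2 terminus of the 1,1-disubstituted alkene, the low temperature and the use of one equivalent of the bulky complex are expected to secure it, since the ring alkene is cis-disubstituted and each of its carbons is flanked by a C–O bond.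

Step 9
Reactants: 11 (3aS,6S,7S,7aS)-7-(hydroxymethyl)-2,2-dimethyl-3a,6,7,7a-tetrahydro-1,3-benzodioxole-6,7-diol; 12 benzoyl chloride
Product: 13 [(3aS,6S,7S,7aS)-6-(benzoyloxy)-7-hydroxy-2,2-dimethyl-3a,6,7,7a-tetrahydro-1,3-benzodioxol-7-yl]methyl benzoate
Conditions: 12 (2.3 equiv), pyridine, CH2Cl2, 0 °C → rt
Reagents that add atoms: benzoyl chloride (12), O=C(Cl)c1ccccc1
Why: Acylation with benzoyl chloride/pyridine (ester formation) should benzoylate the primary O7 and the secondary allylic O2, while the fully substituted tertiary C1 hydroxyl stays free under these unforced conditions.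

Step 10
Reactants: 13 [(3aS,6S,7S,7aS)-6-(benzoyloxy)-7-hydroxy-2,2-dimethyl-3a,6,7,7a-tetrahydro-1,3-benzodioxol-7-yl]methyl benzoate
Product: 14 [(1R,2S,5S,6S)-2-(benzoyloxy)-1,5,6-trihydroxycyclohex-3-en-1-yl]methyl benzoate
Conditions: TFA–H2O (9:1), CH2Cl2, 0 °C
Reagents that add atoms: none
Why: Acid-catalysed ketal hydrolysis releases the cis C5/C6 diol; benzoates are stable to cold aqueous acid, and acyl migration, which is base-promoted, is kept to a minimum.

Step 11
Reactants: 14 [(1R,2S,5S,6S)-2-(benzoyloxy)-1,5,6-trihydroxycyclohex-3-en-1-yl]methyl benzoate; 12 benzoyl chloride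
Product: 16 [(1R,2S,5S,6S)-2,5-bis(benzoyloxy)-1,6-dihydroxycyclohex-3-en-1-yl]methyl benzoate, via O5/O6 dibutylstannylene acetal 15 (not isolated)
Conditions: Bu2SnO (1.1 equiv), toluene, reflux (Dean–Stark); then 12 (1.05 equiv), 0 °C → rt
Reagents that add atoms: benzoyl chloride (12), O=C(Cl)c1ccccc1; dibutyltin oxide Bu2SnO, CCCC[Sn](=O)CCCC, which stays in 15 only
Why: Stannylene-acetal-mediated regioselective acylation: Bu2SnO bridges the cis O5/O6 diol, and the tin acetal should be benzoylated at the allylic, pseudoequatorial and less hindered O5 rather than at O6, which is expected to be axial in the half-chair with C7 equatorial and which neighbours the quaternary C1; the tertiary O1 does not react, and the product is the target.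

**Compound list**

1 | L-chiro-inositol | O[C@H]1[C@@H](O)[C@H](O)[C@@H](O)[C@H](O)[C@@H]1O | starting material
2 | 2,2-dimethoxypropane | COC(C)(C)OC | starting material
3 | 1,2:5,6-di-O-isopropylidene-L-chiro-inositol | O[C@@H]1[C@@H](O)[C@@H]2OC(C)(C)O[C@@H]2[C@H]2OC(C)(C)O[C@@H]12 | intermediate
4 | 3,4-didehydro-3,4-dideoxy-1,2:5,6-di-O-isopropylidene-L-chiro-inositol (conduritol E diacetonide) | C1=C[C@@H]2OC(C)(C)O[C@@H]2[C@H]2OC(C)(C)O[C@@H]12 | intermediate
5 | (3aS,6S,7S,7aR)-2,2-dimethyl-3a,6,7,7a-tetrahydro-1,3-benzodioxole-6,7-diol | O[C@H]1[C@@H](O)C=C[C@@H]2OC(C)(C)O[C@H]12 | intermediate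
6 | (3aS,6S,7R,7aR)-6-{[tert-butyl(dimethyl)silyl]oxy}-2,2-dimethyl-3a,6,7,7a-tetrahydro-1,3-benzodioxol-7-ol | O[C@H]1[C@@H](O[Si](C)(C)C(C)(C)C)C=C[C@@H]2OC(C)(C)O[C@H]12 | intermediate
7 | (3aS,6S,7aS)-6-{[tert-butyl(dimethyl)silyl]oxy}-2,2-dimethyl-3a,7a-dihydro-1,3-benzodioxol-7(6H)-one | O=C1[C@@H](O[Si](C)(C)C(C)(C)C)C=C[C@@H]2OC(C)(C)O[C@H]12 | intermediate
8 | tert-butyl(dimethyl){[(3aS,6S,7aR)-2,2-dimethyl-7-methylidene-3a,6,7,7a-tetrahydro-1,3-benzodioxol-6-yl]oxy}silane | C=C1[C@@H](O[Si](C)(C)C(C)(C)C)C=C[C@@H]2OC(C)(C)O[C@H]12 | intermediate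
9 | (3aS,6S,7aR)-2,2-dimethyl-7-methylidene-3a,6,7,7a-tetrahydro-1,3-benzodioxol-6-ol | C=C1[C@@H](O)C=C[C@@H]2OC(C)(C)O[C@H]12 | intermediate
10 | cyclic osmate ester of 11 across O1 and O7 (dioxo, hexavalent osmium, chelated by TMEDA), not isolated | C[N+]1(C)CC[N+](C)(C)[Os-2]12(=O)(=O)OC[C@]3(O2)[C@@H](O)C=C[C@@H]4OC(C)(C)O[C@H]34 | intermediate
11 | (3aS,6S,7S,7aS)-7-(hydroxymethyl)-2,2-dimethyl-3a,6,7,7a-tetrahydro-1,3-benzodioxole-6,7-diol | OC[C@]1(O)[C@@H](O)C=C[C@@H]2OC(C)(C)O[C@H]12 | intermediate
12 | benzoyl chloride | O=C(Cl)c1ccccc1 | starting material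
13 | [(3aS,6S,7S,7aS)-6-(benzoyloxy)-7-hydroxy-2,2-dimethyl-3a,6,7,7a-tetrahydro-1,3-benzodioxol-7-yl]methyl benzoate | O=C(OC[C@]1(O)[C@@H](OC(=O)c2ccccc2)C=C[C@@H]2OC(C)(C)O[C@H]12)c1ccccc1 | intermediate
14 | [(1R,2S,5S,6S)-2-(benzoyloxy)-1,5,6-trihydroxycyclohex-3-en-1-yl]methyl benzoate | O=C(OC[C@]1(O)[C@@H](OC(=O)c2ccccc2)C=C[C@H](O)[C@@H]1O)c1ccccc1 | intermediate
15 | O5/O6 dibutylstannylene acetal of 14, not isolated | O=C(OC[C@]1(O)[C@@H](OC(=O)c2ccccc2)C=C[C@@H]2O[Sn](CCCC)(CCCC)O[C@H]12)c1ccccc1 | intermediate
16 | [(1R,2S,5S,6S)-2,5-bis(benzoyloxy)-1,6-dihydroxycyclohex-3-en-1-yl]methyl benzoate | O=C(OC[C@]1(O)[C@@H](OC(=O)c2ccccc2)C=C[C@H](OC(=O)c2ccccc2)[C@@H]1O)c1ccccc1 | target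

**Step count**

Total steps: 11. Longest linear sequence: 11 steps (1 → 16).

**Steps most likely to fail**

Step 8 (key step). The ring alkene C3=C4 is also allylic to the directing hydroxyl, so osmium may be delivered there in competition. The polar triol may also be lost while the robust osmate–diamine chelate is cleaved. The fallback sets out from 9 and returns at 13, forming the two C–O bonds in separate events. Hydroxyl-directed epoxidation of 9 with VO(acac)2 (cat.) and tert-butyl hydroperoxide in CH2Cl2 at 0 °C should transfer oxygen to the more nucleophilic 1,1-disubstituted alkene on the face of the C2 hydroxyl. This gives the spiro-epoxide (3aS,6S,7S,7aS)-2,2-dimethyl-3a,6-dihydro-7aH-spiro[1,3-benzodioxole-7,2'-oxiran]-6-ol F1, in which the C1–O bond is already cis to O2. Opening of this 2,3-epoxy alcohol with benzoic acid and Ti(OiPr)4 at its primary carbon C7 should give the monobenzoate [(3aS,6S,7S,7aS)-6,7-dihydroxy-2,2-dimethyl-3a,6,7,7a-tetrahydro-1,3-benzodioxol-7-yl]methyl benzoate F2. Benzoylation of its C2 hydroxyl with 12 in pyridine then gives 13.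

Step 11. Regiocontrol may be lost between O5 and O6, acylation may go too far, or the existing benzoates may migrate toward O1 or O6 while the tin acetal is formed at reflux. The fallback sets out from 14 and returns at 16. It replaces the preformed, stoichiometric tin acetal by catalytic, reversible boron activation at room temperature: 2-aminoethyl diphenylborinate Ph2BOCH2CH2NH2 (10 mol %), 12 and iPr2NEt in MeCN. The borinic acid binds the cis O5/O6 diol as a tetracoordinate borinate and should direct the acyl group to the less hindered pseudoequatorial O5 without heating or a tin alkoxide. No new compound is involved.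

Step 6. At 65 °C the ketone may enolise at C2–H, which is both α to the carbonyl and allylic, and then lose the C5 oxygen by vinylogous β-elimination with aromatisation; methylidene transfer may also stall. The fallback sets out from 7 and returns at 8, building the alkene by addition and elimination instead of by a titanium carbene. Addition of Me3SiCH2Li in the presence of CeCl3 (THF, −78 °C; weakly basic organocerium) should give the β-hydroxysilane (3aS,6S,7aS)-6-{[tert-butyl(dimethyl)silyl]oxy}-2,2-dimethyl-7-[(trimethylsilyl)methyl]-3a,6,7,7a-tetrahydro-1,3-benzodioxol-7-ol F3 as either C7 epimer. Peterson elimination with KH in THF at 0 °C then gives 8; the carbinol configuration is irrelevant because the centre becomes sp2.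

**Further compounds**

F1 | step 8 | (3aS,6S,7S,7aS)-2,2-dimethyl-3a,6-dihydro-7aH-spiro[1,3-benzodioxole-7,2'-oxiran]-6-ol | C1O[C@]12[C@@H](O)C=C[C@@H]3OC(C)(C)O[C@H]23
F2 | step 8 | [(3aS,6S,7S,7aS)-6,7-dihydroxy-2,2-dimethyl-3a,6,7,7a-tetrahydro-1,3-benzodioxol-7-yl]methyl benzoate | O=C(OC[C@]1(O)[C@@H](O)C=C[C@@H]2OC(C)(C)O[C@H]12)c1ccccc1
F3 | step 6 | (3aS,6S,7aS)-6-{[tert-butyl(dimethyl)silyl]oxy}-2,2-dimethyl-7-[(trimethylsilyl)methyl]-3a,6,7,7a-tetrahydro-1,3-benzodioxol-7-ol (C7 configuration not defined) | C[Si](C)(C)CC1(O)[C@@H](O[Si](C)(C)C(C)(C)C)C=C[C@@H]2OC(C)(C)O[C@H]12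
F0 | step 11 | none | none
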